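**Retrosynthetic overview**
- Cut the C7–CH2–C7′ bridge last: an ortho-quinone methide released from a 7-(dimethylaminomethyl)isochroman-6,8-diol (Mannich base) is captured by decarboxycitrinin, the quinone-methide half.
- Both halves come from one triol, (2R,3S)-3-(3,5-dihydroxy-2-methylphenyl)butan-2-ol. The isochroman pyran is closed at the C1–O2 bond by a Mannich-triggered deaminative oxa-cyclisation (key step, new). The quinone-methide pyran is closed by orthoformate annulation.
- The C3–O bond and both stereocentres come from asymmetric hydroboration–oxidation of an (E)-2-aryl-2-butene.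
- The alkene comes from Suzuki coupling of 1-bromo-3,5-dimethoxy-2-methylbenzene, made from 1-bromo-3,5-dimethoxybenzene by formylation and reduction.
- Ring order: arene bought; the two pyran rings are formed in parallel from the triol; the halves are then joined.

Assumption: IpcBH2 made from (−)-α-pinene gives the (2R)-carbinol, by analogy with Brown's phenyl-substituted trisubstituted alkenes; if the sense proved opposite, the reagent from (+)-α-pinene would be used.

**Step 1**
Reactants: 1 1-bromo-3,5-dimethoxybenzene
Product: 3 2-bromo-4,6-dimethoxybenzaldehyde, via aryl iminium dichlorophosphate 2 (not isolated)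
Conditions: POCl3 (1.5 equiv), DMF, 0 → 95 °C; then ice-water
Reagents that add atoms: N,N-dimethylformamide CN(C)C=O; water O
Why: Vilsmeier–Haack formylation goes para to one methoxy group at the ring carbon next to bromine (the site between the two methoxy groups is more hindered), which gives the 2-bromo aldehyde as the major, separable regioisomer.

**Step 2**
Reactants: 3 2-bromo-4,6-dimethoxybenzaldehyde
Product: 4 1-bromo-3,5-dimethoxy-2-methylbenzene
Conditions: Et3SiH (3 equiv), TFA, CH2Cl2, 0 → 25 °C
Reagents that add atoms: none
Why: Ionic hydrogenation reduces the electron-rich aryl aldehyde through its stabilised benzylic cation to the methyl group and leaves the aryl bromide untouched.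

**Step 3**
Reactants: 4 1-bromo-3,5-dimethoxy-2-methylbenzene; 5 (Z)-2-(but-2-en-2-yl)-4,4,5,5-tetramethyl-1,3,2-dioxaborolane
Product: 6 1-[(2E)-but-2-en-2-yl]-3,5-dimethoxy-2-methylbenzene
Conditions: Pd(OAc)2 (3 mol%), SPhos (6 mol%), K3PO4, toluene/H2O 10:1, 90 °C
Reagents that add atoms: none
Why: Suzuki–Miyaura coupling keeps the alkene geometry, so the boronate with cis methyl groups gives the (E)-2-aryl-2-butene needed for the threo product.

**Step 4**
Reactants: 6 1-[(2E)-but-2-en-2-yl]-3,5-dimethoxy-2-methylbenzene
Product: 8 (2R,3S)-3-(3,5-dimethoxy-2-methylphenyl)butan-2-ol, via isopinocampheyl alkyl borane 7 (not isolated)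
Conditions: IpcBH2 [from (−)-α-pinene] (1.2 equiv), THF, −25 °C, 36 h; then 3 M NaOH, 30% H2O2, 0 → 40 °C
Reagents that add atoms: hydrogen peroxide OO
Why: In this Brown asymmetric hydroboration–oxidation the chiral borane adds H–B syn to one face of the E-alkene with boron on the less substituted carbon and the oxidation forms the C3–O bond with retention, so the syn addition fixes the threo relationship and the reagent fixes the absolute configuration (2R,3S).

**Step 5**
Reactants: 8 (2R,3S)-3-(3,5-dimethoxy-2-methylphenyl)butan-2-ol
Product: 9 (2R,3S)-3-(3,5-dihydroxy-2-methylphenyl)butan-2-ol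
Conditions: BBr3 (4 equiv), CH2Cl2, −78 → 0 °C; then H2O
Reagents that add atoms: none
Why: BBr3 ether cleavage (Lewis-acid-assisted SN2 demethylation) frees both phenols at low temperature while the secondary alcohol is held as a borate and returned on hydrolysis, so neither stereocentre is touched.

**Step 6**
Reactants: 9 (2R,3S)-3-(3,5-dihydroxy-2-methylphenyl)butan-2-ol
Product: 11 (3R,4S)-7-[(dimethylamino)methyl]-3,4,5-trimethyl-3,4-dihydro-1H-isochromene-6,8-diol, via bis-Mannich base 10 (not isolated)
Conditions: CH2(NMe2)2 (2.3 equiv), AcOH (10 mol%), 1,4-dioxane, 25 °C, 2 h; then 75 °C, 4 h, slow N2 sweep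
Reagents that add atoms: bis(dimethylamino)methane CN(C)CN(C)C
Why: Proposed new method: a Mannich-triggered deaminative oxa-cyclisation in which the aminal aminomethylates both free ring carbons of the resorcinol (phenol Mannich reaction) to give 10, the aminomethyl group next to the hydroxybutyl chain then loses Me2NH to an ortho-quinone methide that is captured 6-endo by the C3 hydroxyl (oxa-Michael addition, new C1–O2 bond, pyran closed with the oxygen as nucleophile so no stereocentre changes), and the second aminomethyl group between the two phenols has no internal nucleophile, re-adds amine and survives as the handle for the bridge; the closest known reaction types are thermal ortho-quinone-methide generation from phenolic Mannich bases with hetero-nucleophile capture and the oxa-Pictet–Spengler cyclisation (an N,O-acetal/oxocarbenium pathway would give the same product).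

**Step 7**
Reactants: 9 (2R,3S)-3-(3,5-dihydroxy-2-methylphenyl)butan-2-ol
Product: 13 (3R,4S)-6-hydroxy-3,4,5-trimethyl-3,4-dihydro-8H-isochromen-8-one (decarboxycitrinin), via 1-ethoxy cyclic acetal 12 (not isolated)
Conditions: HC(OEt)3 (1.5 equiv), TFA (10 mol%), CH2Cl2, 0 → 25 °C; then 1 M HCl aq., 25 °C, 15 min
Reagents that add atoms: triethyl orthoformate CCOC(OCC)OCC
Why: This is the orthoformate annulation of the classical citrinin end-game (an oxa-Pictet–Spengler reaction at the formate level), in which alcohol exchange tethers a dialkoxycarbenium ion that attacks the adjacent activated ring carbon and acid-induced loss of ethanol from acetal 12 gives the quinone methide without touching a stereocentre.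

**Step 8**
Reactants: 11 (3R,4S)-7-[(dimethylamino)methyl]-3,4,5-trimethyl-3,4-dihydro-1H-isochromene-6,8-diol; 13 (3R,4S)-6-hydroxy-3,4,5-trimethyl-3,4-dihydro-8H-isochromen-8-one
Product: 15 dicitrinone I, via ortho-quinone methide 14 (not isolated)
Conditions: 11 (1.0 equiv), 13 (1.1 equiv), AcOH, 60 °C, Ar, 3 h
Reagents that add atoms: none
Why: Deaminative ortho-quinone-methide generation from the Mannich base followed by Michael addition of the vinylogous-acid carbon C7 of 13 is the standard union for unsymmetrical methylene-bridged phloroglucinol-type dimers, C7 of 13 is the only free nucleophilic carbon in either partner, and acetic acid keeps the released amine protonated so it cannot add to the quinone methide.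

**Compound list**
1 | 1-bromo-3,5-dimethoxybenzene | COc1cc(Br)cc(OC)c1 | starting material
2 | N-[(2-bromo-4,6-dimethoxyphenyl)methylidene]-N-methylmethanaminium dichlorophosphate | COc1cc(Br)c(C=[N+](C)C)c(OC)c1.[O-]P(Cl)(Cl)=O | intermediate
3 | 2-bromo-4,6-dimethoxybenzaldehyde | COc1cc(Br)c(C=O)c(OC)c1 | intermediate
4 | 1-bromo-3,5-dimethoxy-2-methylbenzene | COc1cc(Br)c(C)c(OC)c1 | intermediate
5 | (Z)-2-(but-2-en-2-yl)-4,4,5,5-tetramethyl-1,3,2-dioxaborolane (methyl groups cis; also made in one step from 2-butyne and pinacolborane) | C/C=C(\C)B1OC(C)(C)C(C)(C)O1 | starting material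
6 | 1-[(2E)-but-2-en-2-yl]-3,5-dimethoxy-2-methylbenzene | C/C=C(\C)c1cc(OC)cc(OC)c1C | intermediate
7 | dialkylborane IpcB(H)R: Ipc = isopinocampheyl from (−)-α-pinene, R = the 3-(3,5-dimethoxy-2-methylphenyl)butan-2-yl group with the configuration of 8 (B in place of OH) | C[C@@H]1[C@@H](B[C@H](C)[C@@H](C)c3cc(OC)cc(OC)c3C)C[C@H]2C[C@@H]1C2(C)C | intermediate
8 | (2R,3S)-3-(3,5-dimethoxy-2-methylphenyl)butan-2-ol | C[C@@H](O)[C@@H](C)c1cc(OC)cc(OC)c1C | intermediate
9 | (2R,3S)-3-(3,5-dihydroxy-2-methylphenyl)butan-2-ol | C[C@@H](O)[C@@H](C)c1cc(O)cc(O)c1C | intermediate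
10 | (2R,3S)-3-{2,4-bis[(dimethylamino)methyl]-3,5-dihydroxy-6-methylphenyl}butan-2-ol | C[C@@H](O)[C@@H](C)c1c(C)c(O)c(CN(C)C)c(O)c1CN(C)C | intermediate
11 | (3R,4S)-7-[(dimethylamino)methyl]-3,4,5-trimethyl-3,4-dihydro-1H-isochromene-6,8-diol | Oc1c(CN(C)C)c(O)c(C)c2c1CO[C@H](C)[C@H]2C | intermediate
12 | (3R,4S)-1-ethoxy-3,4,5-trimethyl-3,4-dihydro-1H-isochromene-6,8-diol (both C1 epimers) | Oc1cc(O)c(C)c2c1C(OCC)O[C@H](C)[C@H]2C | intermediate
13 | (3R,4S)-6-hydroxy-3,4,5-trimethyl-3,4-dihydro-8H-isochromen-8-one (decarboxycitrinin) | CC1=C2C(=CO[C@H](C)[C@H]2C)C(=O)C=C1O | intermediate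
14 | (3R,4S)-8-hydroxy-3,4,5-trimethyl-7-methylidene-3,4-dihydro-1H-isochromen-6(7H)-one | C=C1C(=O)C(C)=C2C(=C1O)CO[C@H](C)[C@H]2C | intermediate
15 | dicitrinone I, (3R,4S)-7-{[(3R,4S)-6,8-dihydroxy-3,4,5-trimethyl-3,4-dihydro-1H-isochromen-7-yl]methyl}-6-hydroxy-3,4,5-trimethyl-3,4-dihydro-8H-isochromen-8-one | CC1=C2C(=CO[C@H](C)[C@H]2C)C(=O)C(Cc2c(O)c(C)c3c(c2O)CO[C@H](C)[C@H]3C)=C1O | target

**Totals and risks**
Total step count: 8. Longest linear sequence: 7 (steps 1–5, then 6 or 7, then 8).

The three steps most likely to fail are 6, 7 and 8.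

Step 6 is the proposed new cascade; ring closure could stall at 10, or the second aminomethyl group could be lost. The fallback uses known chemistry and sets out from 9. A classical oxa-Pictet–Spengler reaction with paraformaldehyde (1.0 equiv, cat. TsOH, MeCN, 25 °C) gives (3R,4S)-3,4,5-trimethyl-3,4-dihydro-1H-isochromene-6,8-diol F1. An ordinary phenol Mannich reaction (37% aq. CH2O, 40% aq. Me2NH, EtOH, 25 °C) at its only free ring carbon then comes back to the route at 11.

Step 7 could suffer C-formylation at the ring carbon between the two phenols of 9, or over-reaction of 13 with the orthoformate. The fallback sets out from 9 and builds the pyran at the formaldehyde level before oxidising it. The oxa-Pictet–Spengler reaction described above gives (3R,4S)-3,4,5-trimethyl-3,4-dihydro-1H-isochromene-6,8-diol F2 (the same substance as F1). DDQ (1.0 equiv, dioxane, 10 °C) then abstracts hydride from C1, which is activated by the ring oxygen and the ortho and para hydroxyls, and proton loss comes back to the route at 13.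

Step 8 could fail through oligomerisation of 14 or acid sensitivity of 13. The fallback sets out from 9, makes the symmetrical dimer first and differentiates the halves by oxidation. Paraformaldehyde (1.5 equiv, cat. TFA, MeCN, 25 °C) closes both pyran rings and bridges them to 7,7'-methylenebis[(3R,4S)-3,4,5-trimethyl-3,4-dihydro-1H-isochromene-6,8-diol] F3. DDQ (1.0 equiv, CH2Cl2/dioxane, −20 °C) then dehydrogenates one isochroman half at C1 to the quinone methide and comes back to the route at 15. Mono-oxidation is at best statistical, and recovered F3 is recycled.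

**Further compounds**
F1 | step 6 | (3R,4S)-3,4,5-trimethyl-3,4-dihydro-1H-isochromene-6,8-diol | Oc1cc(O)c(C)c2c1CO[C@H](C)[C@H]2C
F2 | step 7 | (3R,4S)-3,4,5-trimethyl-3,4-dihydro-1H-isochromene-6,8-diol | Oc1cc(O)c(C)c2c1CO[C@H](C)[C@H]2C
F3 | step 8 | 7,7'-methylenebis[(3R,4S)-3,4,5-trimethyl-3,4-dihydro-1H-isochromene-6,8-diol] | Oc1c(Cc3c(O)c(C)c4c(c3O)CO[C@H](C)[C@H]4C)c(O)c(C)c2c1CO[C@H](C)[C@H]2C
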